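## The problem

Target 15 is an achiral isoflavone: a benzopyran-4-one (benzene ring A fused to pyranone ring C) that carries the 4-methoxyphenyl ring B on C3, a methoxy group on C8 and a prenyl (3-methylbut-2-enyl) ether on O7. With no stereocentre, the difficulties are all of placement and order. Ring A is a 1,2,3,4-tetrasubstituted benzene in which C7, C8 and C8a bear oxygen and C4a bears the C4 carbonyl, and the oxygens on C7 and C8 must receive different alkyl groups without ambiguity. The prenyl aryl ether is the fragile group: it ionises under Brønsted or Lewis acid, rearranges on strong heating, and its alkene is reduced by hydrogen over palladium. The pyranone is opened by hydroxide at C2, so strongly basic aqueous steps belong before ring closure. The skeletal issue is C3, which is bonded to ring B, to the ketone carbon C4 and to C2 (aldehyde oxidation level, bound to O1), a branched 1,2-diaryl three-carbon unit, whereas an aldol condensation gives the linear 1,3-diaryl chain. The same feature offers the solution: the carbon that carries the 4-methoxyphenyl group is an excellent cation site, so in a chalcone epoxide the aroyl group can shift onto it, which makes the branched unit and leaves the neighbouring carbon as the aldehyde needed for C2.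

## Retrosynthesis

**15 ⇒ 13 + 14.** The O7–CH2 bond of the prenyl ether is cut first. The prenyl group would survive neither the Lewis acid of the rearrangement nor hydrogenolysis, so it cannot be carried from an earlier stage. The precursors are the hydroxyisoflavone 13 and prenyl bromide 14. Because 13 has a single free hydroxyl, the forward alkylation needs only O- over C-selectivity under mild base.

**13 ⇒ 10.** Ring C is opened at O1–C2 and the C2=C3 double bond is traced back to a formyl group. This passes through the cyclic hemiacetal 12 and its open diphenol 11 to the bis-benzyl keto-aldehyde 10. Cutting O1–C2 is preferred to cutting C2–C3 (one-carbon insertion into a deoxybenzoin) because it keeps C2 on C3, which is exactly what the rearrangement supplies. The forward step must remove two benzyl ethers without reducing the aryl ketone, after which six-membered hemiacetal formation and dehydration to the aromatic pyranone follow.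

**10 ⇒ 9 (key disconnection).** The C3–C4 bond is cut and the aroyl carbon is returned to the neighbouring carbon, with an oxirane across the two. This converts the branched 2-aryl-3-oxopropanal 10 into the linear trans-epoxy ketone 9. No other single disconnection turns the isoflavone C3 unit into an aldol-derived chain. The forward reaction must ionise the epoxide only at the carbon bearing the 4-methoxyphenyl group and migrate acyl rather than hydride.

**9 ⇒ 8.** The two C–O bonds of the oxirane are cut to give the E-chalcone 8. Nucleophilic epoxidation is chosen over peracid oxidation because the alkene is an enone and both aryl rings are electron-rich enough to be attacked by an electrophilic oxidant. The forward step asks for conjugate addition of hydroperoxide to a rather electron-rich enone.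

**8 ⇒ 5 + 6.** The Cα=Cβ bond is cut by a retro-Claisen–Schmidt condensation. It gives the acetophenone 5 and 4-methoxybenzaldehyde 6, so ring B with its methoxy group is bought complete. The aldehyde cannot enolise and the ketone has only one enolisable site, so the forward condensation has no regiochemical question.

**5 ⇒ 2 + 3.** Both O–CH2Ph bonds are cut, through the mono-ether 4, to the dihydroxyacetophenone 2 and benzyl bromide 3. Protection is placed before the condensation because a free ortho-hydroxyl would divert the alkaline peroxide step to flavonol or aurone formation and would capture the cation in the key step. Benzyl is chosen because it tolerates hydroxide, peroxide and a brief Lewis-acid treatment and is later removed without touching the two methyl ethers.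

**2 ⇒ 1.** The aryl–acetyl bond is cut to give 2-methoxyresorcinol 1 and a simple acetyl donor. Compound 1 already holds the C8 methoxy group between the two oxygens that become O1 and O7, which settles the methyl-versus-prenyl question at the start. Its two activated positions are equivalent, so the forward acylation has only one possible regiochemical outcome.

## Roads not taken

**Alternative 1:** Ring C is cut at three bonds at once: C4a–C4, C4–C3 and O1–C2. Ring A then comes from 4-iodo-2-methoxybenzene-1,3-diol A1, the carbon C4 from carbon monoxide A2, and C2, C3 and ring B from the enol ether (E)-1-methoxy-2-(4-methoxyphenyl)ethene A3.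

- Forward key step: zerovalent palladium, formed from Pd(OAc)2, 1,3-bis(diphenylphosphino)propane and NEt3, would insert into the carbon–iodine bond of A1 and take up A2 to give an aroyl–palladium species. This would acylate A3, and after β-hydride elimination the ortho-hydroxyl would displace methoxide to give 7-hydroxy-8-methoxy-3-(4-methoxyphenyl)-4H-chromen-4-one A4, which is the same compound as 13.
- Merits: A1 is one iodination away from 1 and A3 one olefination away from 6. Compound A4 would be reached in a longest linear sequence of two steps, against six for 13 in the chosen plan, and with full convergence.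
- Weak points: carbonylative annulations of 2-iodophenols are established with terminal alkynes and give 2-substituted chromones. For a 3-aryl product the aroyl group must add to the aryl-bearing carbon of A3. Both the oxygen substituent (under a chelating bisphosphine) and the aryl group direct carbopalladation to the oxygen-bearing carbon, which leads towards 2-aryl rather than 3-aryl heterocycles. The diol A1 also has two free phenols that can trap the aroyl–palladium intermediate as esters, and mono-iodination of 1 must be stopped cleanly.
- Comparison: this road is clearly better in length and convergence, but its central bond formation runs against the intrinsic regiochemical bias of the alkene. The chosen plan sets against it a key step whose regiochemistry follows from cation stability, and steps of established type throughout.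

**Alternative 2:** Ring A is cut at C4a–C8a and C5–C6 and built by cycloaddition.

- Forward key step: Diels–Alder reaction of 1,2-dimethoxy-1,3-bis(trimethylsilyloxy)buta-1,3-diene A5 with 1-(4-methoxyphenyl)but-3-yn-2-one A6, then loss of methanol and desilylation, would give the deoxybenzoin 1-(2,4-dihydroxy-3-methoxyphenyl)-2-(4-methoxyphenyl)ethanone A7. One-carbon insertion between the methylene carbon of A7 and its ortho-hydroxyl would give 13, and prenylation would give 15.
- Merits: the polarity of the two partners fixes the 1,2,3-trioxygenation pattern (the CH2 terminus of A5 adds to the β-carbon of A6). The C8 methoxy group is distinguished from the hydroxyls from the outset. The endgame from A7 is two steps, shorter than the five that separate 5 from 15.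
- Weak points: the diene A5 is a moisture-sensitive bis-silyl compound that needs its own preparation. The ynone A6 has an acidic benzylic CH2 between aryl and carbonyl and is prone to isomerisation and polymerisation. Above all, the cycloaddition builds a ring that can be bought: the deoxybenzoin A7 is the product expected from a single Friedel–Crafts acylation of 1 with 4-methoxyphenylacetic acid A8, so that 1 and A8 would replace both cycloaddition partners.
- Comparison: as a Diels–Alder route it is longer and more delicate than the chosen plan, which takes every carbon of ring A from 1. The deoxybenzoin endgame itself is shorter than the epoxide sequence, and if A7 were made by direct acylation with A8 the whole route would be shorter. The chosen plan can set against this only that ring B enters as an aldehyde under mild base and that all C–C bond formation after step 1 occurs at or below room temperature.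

**Alternative 3:** The C8–O bond is cut, and the C8 oxygen is introduced late on formononetin A9.

- Forward key step: ortho-formylation of A9 gives 8-formylformononetin A10. Acidic hydrogen peroxide in methanol (Dakin oxidation) then acts on A10 so that C8 shifts from the formyl carbon to oxygen and, after formate cleavage, gives 7,8-dihydroxy-3-(4-methoxyphenyl)-4H-chromen-4-one A11. The diol A11 would then be prenylated at O7 with 14 and methylated at O8.
- Merits: the route starts from an intact isoflavone and needs four steps. The acidic peroxide conditions spare C2 of the pyranone from hydroperoxide anion.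
- Weak points: formylation of A9 must choose C8 over C6. The Dakin shift in A10 involves a ring whose 7-oxygen is conjugated with the C4 carbonyl, which lowers its migratory aptitude and invites over-oxidation of A10 to the acid. The two hydroxyls of A11 must be told apart by acidity alone (O7, para-conjugated to C4=O, first), and a slip gives a regioisomer that is hard to detect. The catechol A11 is also air-sensitive under base.
- Comparison: in step count this road is better (four against seven). The chosen plan sets against it that the O8 methyl group is present in 1 from the start and that only one hydroxyl exists when 14 is introduced. No step therefore depends on discriminating two phenols or on oxidising a deactivated aldehyde.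

Key step: step 5

## Route

Remark: compound 10 is drawn as the keto-aldehyde. It is expected to exist largely as its chelated enol, so its C2 is not a controllable stereocentre, and 9 is used as the racemate.

Step 1
Reactants: 1 2-methoxyresorcinol (2-methoxybenzene-1,3-diol)
Product: 2 1-(2,4-dihydroxy-3-methoxyphenyl)ethan-1-one
Conditions: AcOH, BF3·OEt2, 90 °C; aq. NaOAc work-up
Reagents that add atoms: acetic acid, CC(=O)O
Why: Friedel–Crafts (Nencki-type) C-acylation of a resorcinol; C4 and C6 of 1 are equivalent, each ortho to one hydroxyl and para to the other, whereas C5 is activated only by the twisted central methoxy group, and the hydrogen-bonded acetyl group deactivates the ring towards a second acylation.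

Step 2
Reactants: 2 1-(2,4-dihydroxy-3-methoxyphenyl)ethan-1-one, 3 benzyl bromide
Product: 5 1-[2,4-bis(benzyloxy)-3-methoxyphenyl]ethan-1-one, via 1-[4-(benzyloxy)-2-hydroxy-3-methoxyphenyl]ethan-1-one 4 (not isolated)
Conditions: BnBr, K2CO3, KI (cat.), DMF, 70 °C
Reagents that add atoms: benzyl bromide (3), BrCc1ccccc1
Why: Double Williamson etherification; the unchelated, more acidic 4-hydroxyl reacts first, and excess reagent with heat in a dipolar solvent then alkylates the hydrogen-bonded 2-hydroxyl, while carbonate is too weak to enolise the ketone for C-benzylation.

Step 3
Reactants: 5 1-[2,4-bis(benzyloxy)-3-methoxyphenyl]ethan-1-one, 6 4-methoxybenzaldehyde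
Product: 8 (2E)-1-[2,4-bis(benzyloxy)-3-methoxyphenyl]-3-(4-methoxyphenyl)prop-2-en-1-one, via racemic 1-[2,4-bis(benzyloxy)-3-methoxyphenyl]-3-hydroxy-3-(4-methoxyphenyl)propan-1-one 7 (not isolated)
Conditions: KOH, EtOH/THF, rt
Reagents that add atoms: none
Why: Claisen–Schmidt condensation between a methyl ketone with one enolisable site and a non-enolisable aldehyde; E1cB dehydration of aldol 7 gives the conjugated E-alkene, and benzyl and methyl ethers are inert to hydroxide.

Step 4
Reactants: 8 (2E)-1-[2,4-bis(benzyloxy)-3-methoxyphenyl]-3-(4-methoxyphenyl)prop-2-en-1-one
Product: 9 rac-[2,4-bis(benzyloxy)-3-methoxyphenyl][(2S,3R)-3-(4-methoxyphenyl)oxiran-2-yl]methanone (trans-epoxide, racemate)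
Conditions: 30% aq. H2O2, NaOH, MeOH/THF, 0 °C to rt
Reagents that add atoms: hydrogen peroxide, OO
Why: Weitz–Scheffer nucleophilic epoxidation: hydroperoxide adds to the β-carbon and the enolate closes onto oxygen with loss of hydroxide; the freely rotating enolate closes to the trans-oxirane with aryl and aroyl on opposite faces, which sets the relative configuration, and no absolute control is needed because both centres are destroyed later. The benzyl ether on the ortho-oxygen prevents flavonol formation.

Step 5
Reactants: 9 rac-[2,4-bis(benzyloxy)-3-methoxyphenyl][(2S,3R)-3-(4-methoxyphenyl)oxiran-2-yl]methanone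
Product: 10 rac-3-[2,4-bis(benzyloxy)-3-methoxyphenyl]-2-(4-methoxyphenyl)-3-oxopropanal
Conditions: BF3·OEt2, CH2Cl2, 0 °C, short contact time; cold water quench
Reagents that add atoms: none
Why: BF3 binds the oxirane oxygen and the C–O bond at the carbon bearing the 4-methoxyphenyl group lengthens, because that carbon is a 4-methoxybenzylic cation site whereas the other oxirane carbon lies next to a carbonyl group and cannot carry positive charge. As this bond breaks, the aroyl group on the neighbouring carbon shifts with its bonding pair onto the benzylic carbon (a 1,2-acyl shift of semipinacol type), the remaining C–O bond becomes the formyl C=O and BF3 is released, so the C3–C4 bond of the isoflavone is formed and the carbon that lost the aroyl group becomes the aldehyde C2. The closest known reaction type is the Lewis-acid (Meinwald-type) rearrangement of α,β-epoxy ketones, specifically the BF3-promoted conversion of chalcone epoxides into 2-aryl-3-oxopropanals used as an isoflavone entry. No ring is closed, and the only new stereocentre, C2 of the propanal, lies between two carbonyl groups, is lost by enolisation and disappears on aromatisation, so it needs no control. The step needs three selectivities: ionisation at the benzylic carbon only, acyl in preference to hydride migration (a hydride shift would give the 1,2-diketone), and no capture of the cation by an internal oxygen. The first two are secured by the 4-methoxyphenyl donor and by the high migratory aptitude of an acyl group held anti to the departing oxygen in the trans-epoxide, the third by the benzyl ether on the ortho-oxygen of the aroyl ring. A non-nucleophilic solvent, low temperature, a short contact time and a neutral cold quench limit fluoride capture and retro-Claisen loss of the formyl group, and 10 is taken on crude.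

Step 6
Reactants: 10 rac-3-[2,4-bis(benzyloxy)-3-methoxyphenyl]-2-(4-methoxyphenyl)-3-oxopropanal
Product: 13 7-hydroxy-8-methoxy-3-(4-methoxyphenyl)-4H-chromen-4-one, via 3-(2,4-dihydroxy-3-methoxyphenyl)-2-(4-methoxyphenyl)-3-oxopropanal 11 (not isolated), via 2,7-dihydroxy-8-methoxy-3-(4-methoxyphenyl)chroman-4-one 12 (not isolated)
Conditions: H2 (1 atm), 10% Pd/C, EtOAc, rt; filter; then conc. HCl (cat.), MeOH, 60 °C
Reagents that add atoms: none
Why: Hydrogenolysis of both benzyl ethers over palladium on carbon frees the phenols under neutral conditions, the ortho-hydroxyl of 11 adds to the formyl group to give the six-membered hemiacetal 12, and acid-catalysed dehydration (the classical 2-hydroxyisoflavanone to isoflavone conversion) aromatises ring C. The catalyst is removed before the acid is added so that the new C2=C3 bond is not exposed to hydrogen, and the methyl ethers are untouched.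

Step 7
Reactants: 13 7-hydroxy-8-methoxy-3-(4-methoxyphenyl)-4H-chromen-4-one, 14 prenyl bromide (1-bromo-3-methylbut-2-ene)
Product: 15 8-methoxy-3-(4-methoxyphenyl)-7-[(3-methylbut-2-en-1-yl)oxy]-4H-chromen-4-one
Conditions: prenyl bromide, K2CO3, acetone, reflux
Reagents that add atoms: prenyl bromide (14), CC(C)=CCBr
Why: Williamson ether synthesis; the only hydroxyl of 13 is the acidic 7-OH (a vinylogous acid through C4=O), its phenoxide displaces bromide at the primary allylic carbon by SN2, and carbonate in acetone with a non-acidic work-up leaves the pyranone and the new prenyl ether intact.

## Compound list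

1 | 2-methoxyresorcinol (2-methoxybenzene-1,3-diol) | COc1c(O)cccc1O | starting material
2 | 1-(2,4-dihydroxy-3-methoxyphenyl)ethan-1-one | CC(=O)c1ccc(O)c(OC)c1O | intermediate
3 | benzyl bromide | BrCc1ccccc1 | starting material
4 | 1-[4-(benzyloxy)-2-hydroxy-3-methoxyphenyl]ethan-1-one (not isolated) | CC(=O)c1ccc(OCc2ccccc2)c(OC)c1O | intermediate
5 | 1-[2,4-bis(benzyloxy)-3-methoxyphenyl]ethan-1-one | CC(=O)c1ccc(OCc2ccccc2)c(OC)c1OCc1ccccc1 | intermediate
6 | 4-methoxybenzaldehyde | COc1ccc(C=O)cc1 | starting material
7 | racemic 1-[2,4-bis(benzyloxy)-3-methoxyphenyl]-3-hydroxy-3-(4-methoxyphenyl)propan-1-one (not isolated) | O=C(CC(O)c1ccc(OC)cc1)c1ccc(OCc2ccccc2)c(OC)c1OCc1ccccc1 | intermediate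
8 | (2E)-1-[2,4-bis(benzyloxy)-3-methoxyphenyl]-3-(4-methoxyphenyl)prop-2-en-1-one | O=C(/C=C/c1ccc(OC)cc1)c1ccc(OCc2ccccc2)c(OC)c1OCc1ccccc1 | intermediate
9 | rac-[2,4-bis(benzyloxy)-3-methoxyphenyl][(2S,3R)-3-(4-methoxyphenyl)oxiran-2-yl]methanone (trans; racemate, one enantiomer drawn) | O=C(c1ccc(OCc2ccccc2)c(OC)c1OCc1ccccc1)[C@H]1O[C@@H]1c1ccc(OC)cc1 | intermediate
10 | rac-3-[2,4-bis(benzyloxy)-3-methoxyphenyl]-2-(4-methoxyphenyl)-3-oxopropanal (racemic, enolisable centre) | O=CC(c1ccc(OC)cc1)C(=O)c1ccc(OCc2ccccc2)c(OC)c1OCc1ccccc1 | intermediate
11 | 3-(2,4-dihydroxy-3-methoxyphenyl)-2-(4-methoxyphenyl)-3-oxopropanal (racemic, not isolated) | O=CC(c1ccc(OC)cc1)C(=O)c1ccc(O)c(OC)c1O | intermediate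
12 | 2,7-dihydroxy-8-methoxy-3-(4-methoxyphenyl)chroman-4-one (mixture of racemic diastereomers, not isolated) | COc1ccc(C2C(O)Oc3c(OC)c(O)ccc3C2=O)cc1 | intermediate
13 | 7-hydroxy-8-methoxy-3-(4-methoxyphenyl)-4H-chromen-4-one | COc1ccc(-c2coc3c(OC)c(O)ccc3c2=O)cc1 | intermediate
14 | prenyl bromide (1-bromo-3-methylbut-2-ene) | CC(C)=CCBr | starting material
15 | 8-methoxy-3-(4-methoxyphenyl)-7-[(3-methylbut-2-en-1-yl)oxy]-4H-chromen-4-one | COc1ccc(-c2coc3c(OC)c(OCC=C(C)C)ccc3c2=O)cc1 | target

## Step count and risks

Total step count: 7. Longest linear sequence: 7 steps (1 to 15).

**Step 5 (key step).** What may go wrong: capture of the benzylic cation by fluoride, or by the ortho-benzyloxy oxygen with loss of the benzyl group, in place of acyl migration; and retro-Claisen loss of the formyl group from the product during work-up.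
Fallback: setting out from chalcone 8, oxidative 1,2-aryl migration with Tl(NO3)3·3H2O (trivalent thallium) in MeOH/HC(OMe)3 would move the 4-methoxyphenyl group from the β- to the α-carbon. It should give the acetal 1-[2,4-bis(benzyloxy)-3-methoxyphenyl]-3,3-dimethoxy-2-(4-methoxyphenyl)propan-1-one F1. Hydrogenolysis of F1 (H2, Pd/C, EtOAc) followed by warming with methanolic HCl would close ring C with loss of methanol and return to the route at 13. This replaces epoxidation and acyl shift by an aryl shift that reaches the same branched skeleton.

**Step 6.** What may go wrong: over-reduction (hydrogenation of the C2=C3 bond if dehydration begins on the catalyst, or reduction of the aryl ketone), incomplete cleavage of the hindered benzyl ether next to the carbonyl, or deformylation before ring closure.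
Fallback: setting out from 10, non-reductive debenzylation with BCl3 and pentamethylbenzene as cation scavenger in CH2Cl2 at −78 °C, then methanolic HCl, would give 13 through the same intermediates 11 and 12. No new compound is made.

**Step 4.** What may go wrong: sluggish conjugate addition of hydroperoxide to an enone deactivated by the 4-methoxyphenyl donor and the electron-rich aroyl ring, with retro-aldol cleavage on prolonged exposure to base, and solvolytic opening of the acid-sensitive epoxide on work-up.
Fallback: setting out from 5, α-bromination with PhNMe3Br3 in THF would give 1-[2,4-bis(benzyloxy)-3-methoxyphenyl]-2-bromoethan-1-one F2. Darzens condensation of F2 with aldehyde 6 (NaOMe, MeOH/THF, 0 °C) should give the trans-epoxy ketone directly, returning to the route at 9 and bypassing 8.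

**Step 1.** What may go wrong: O-acylation without transfer to carbon, a second acylation, or Lewis-acid demethylation of the crowded central methoxy group at 90 °C.
Fallback: setting out from 1, double benzylation with 3 (K2CO3, DMF) would give 1,3-bis(benzyloxy)-2-methoxybenzene F3. Bromination with NBS in MeCN at the position para to one benzyloxy group would give 1,3-bis(benzyloxy)-4-bromo-2-methoxybenzene F4. Bromine–lithium exchange (n-BuLi, THF, −78 °C) and acylation of the aryllithium with N-methoxy-N-methylacetamide would return to the route at 5, bypassing 2 and 4.

## Further compounds

F1 | step 5 | 1-[2,4-bis(benzyloxy)-3-methoxyphenyl]-3,3-dimethoxy-2-(4-methoxyphenyl)propan-1-one (racemic) | COC(OC)C(c1ccc(OC)cc1)C(=O)c1ccc(OCc2ccccc2)c(OC)c1OCc1ccccc1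
F0 | step 6 | none | none
F2 | step 4 | 1-[2,4-bis(benzyloxy)-3-methoxyphenyl]-2-bromoethan-1-one | O=C(CBr)c1ccc(OCc2ccccc2)c(OC)c1OCc1ccccc1
F3 | step 1 | 1,3-bis(benzyloxy)-2-methoxybenzene | COc1c(OCc2ccccc2)cccc1OCc1ccccc1
F4 | step 1 | 1,3-bis(benzyloxy)-4-bromo-2-methoxybenzene | COc1c(OCc2ccccc2)ccc(Br)c1OCc1ccccc1
A1 | alternative 1 | 4-iodo-2-methoxybenzene-1,3-diol | COc1c(O)ccc(I)c1O
A2 | alternative 1 | carbon monoxide | [C-]#[O+]
A3 | alternative 1 | (E)-1-methoxy-2-(4-methoxyphenyl)ethene | CO/C=C/c1ccc(OC)cc1
A4 | alternative 1 | 7-hydroxy-8-methoxy-3-(4-methoxyphenyl)-4H-chromen-4-one (identical with 13) | COc1ccc(-c2coc3c(OC)c(O)ccc3c2=O)cc1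
A5 | alternative 2 | 1,2-dimethoxy-1,3-bis(trimethylsilyloxy)buta-1,3-diene (C1=C2 geometry not defined) | COC(O[Si](C)(C)C)=C(OC)C(=C)O[Si](C)(C)C
A6 | alternative 2 | 1-(4-methoxyphenyl)but-3-yn-2-one | C#CC(=O)Cc1ccc(OC)cc1
A7 | alternative 2 | 1-(2,4-dihydroxy-3-methoxyphenyl)-2-(4-methoxyphenyl)ethanone | COc1ccc(CC(=O)c2ccc(O)c(OC)c2O)cc1
A8 | alternative 2 | 4-methoxyphenylacetic acid | COc1ccc(CC(=O)O)cc1
A9 | alternative 3 | formononetin, 7-hydroxy-3-(4-methoxyphenyl)-4H-chromen-4-one | COc1ccc(-c2coc3cc(O)ccc3c2=O)cc1
A10 | alternative 3 | 8-formylformononetin, 7-hydroxy-3-(4-methoxyphenyl)-4-oxo-4H-chromene-8-carbaldehyde | COc1ccc(-c2coc3c(C=O)c(O)ccc3c2=O)cc1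
A11 | alternative 3 | 7,8-dihydroxy-3-(4-methoxyphenyl)-4H-chromen-4-one | COc1ccc(-c2coc3c(O)c(O)ccc3c2=O)cc1
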